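**Strategy**

Everything rests on cutting the C9–C10 bond of the heneicosanoyl chain: two unactivated sp3 CH2 carbons in an unbranched chain, eight bonds from the ester carbonyl carbon (C1) and far from the benzene ring, so neither offers a polar handle. Both are therefore made from carboxylates. A mixed Kolbe electrolysis oxidises tridecanoic acid and the mono(2-phenylethyl) ester of sebacic acid at platinum; each loses CO2 and the two primary radicals combine, a union of two carbons of like polarity. The precursors are two carboxylic acids holding one carbon each more than the halves they deliver, with the phenethyl ester already in place, so the coupling completes the target.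

Key step: step 2

Assumption: sebacic acid, 2-phenylethanol and tridecanoic acid are taken as commercial. The target has no stereocenter. The two transient alkyl radicals of the electrolysis are numbered as non-isolated intermediates.

**Route**

Step 1
Reactants: 1 sebacic acid (decanedioic acid); 2 2-phenylethanol
Product: 3 10-oxo-10-(2-phenylethoxy)decanoic acid (sebacic acid mono(2-phenylethyl) ester)
Conditions: 1 (3 equiv), 2 (1 equiv), TsOH·H2O (cat.), toluene, reflux, Dean–Stark; cool, filter off excess 1; chromatography
Reagents that add atoms: none
Why: Fischer esterification with azeotropic removal of water is statistical on the symmetric diacid, the threefold excess of 1 should hold diester formation down, and the half ester should be separable from the neutral diester on silica and from 1 by the poor solubility of 1 in cold toluene.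

Step 2
Reactants: 3 10-oxo-10-(2-phenylethoxy)decanoic acid; 4 tridecanoic acid
Product: 7 2-phenylethyl heneicosanoate, via dodecyl radical 5 (not isolated), via 8-(2-phenylethoxycarbonyl)octyl radical 6 (not isolated)
Conditions: undivided cell, smooth Pt anode/Pt cathode, 3 (1 equiv), 4 (4 equiv), KOH (5 mol% of total acid), MeOH, 45–50 °C, constant current ca. 0.3 A cm⁻², stopped while still weakly acidic; AcOH quench; chromatography
Reagents that add atoms: none
Why: Mixed (crossed) Kolbe electrolysis: each carboxylate is oxidised by one electron at the platinum anode, the acyloxy radicals lose CO2 at once, and the primary radicals 5 and 6, formed side by side in high concentration at the electrode surface, combine to the C9–C10 bond of the chain. Cross-coupling of a fatty acid with a half ester of a diacid is the classical Kolbe route to long-chain esters, so the reaction type is known on this substrate class. No ring is closed and no stereocenter is formed. The step needs the one-electron radical path to win over further oxidation to carbocations (Hofer–Moest), which the unbranched, unstabilised primary radicals, the smooth Pt anode, the high current density and the weakly acidic medium should secure. It also needs cross- over homo-coupling, which is statistical; the fourfold excess of 4 should send most radicals 6 into the cross product, and the homo-dimers tetracosane (no ester) and bis(2-phenylethyl) octadecanedioate (two esters) differ from the monoester 7 in polarity and should be removed on silica. The phenethyl ester sits eight carbons from the radical centre and should survive as long as the bulk solution stays acidic, which is why the electrolysis is stopped before the acid is used up.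

**Compound list**

1 | sebacic acid (decanedioic acid) | OC(=O)CCCCCCCCC(=O)O | starting material
2 | 2-phenylethanol | OCCc1ccccc1 | starting material
3 | 10-oxo-10-(2-phenylethoxy)decanoic acid | OC(=O)CCCCCCCCC(=O)OCCc1ccccc1 | intermediate
4 | tridecanoic acid | CCCCCCCCCCCCC(=O)O | starting material
5 | dodecyl radical | CCCCCCCCCCC[CH2] | intermediate
6 | 8-(2-phenylethoxycarbonyl)octyl radical | [CH2]CCCCCCCC(=O)OCCc1ccccc1 | intermediate
7 | 2-phenylethyl heneicosanoate | CCCCCCCCCCCCCCCCCCCCC(=O)OCCc1ccccc1 | target

**Step count and risks**

Total step count: 2. Longest linear sequence: 2 steps (1 → 3 → 7).

The route has only two steps, so both are ranked, the riskier first.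

Step 2 (key step). What may go wrong: the statistical pairing of radicals may give mainly homo-dimers if the two carboxylates are discharged at unequal rates. The phenethyl ester may undergo methanolysis if the solution near the cathode turns basic. The waxy products may form a film on the anode and divert the current to solvent oxidation. Fallback, from 3 back to 7: the free acid of 3 would be converted with N-hydroxyphthalimide, N,N'-diisopropylcarbodiimide and catalytic DMAP in CH2Cl2 into the redox-active ester 1-(1,3-dioxoisoindolin-2-yl) 10-(2-phenylethyl) decanedioate F1. Commercial 1-bromododecane (CCCCCCCCCCCCBr) would be turned with zinc dust and LiCl in THF into dodecylzinc bromide F2. A nickel-catalysed decarboxylative alkyl–alkyl cross-coupling of F1 with F2 (NiCl2·glyme, 4,4'-di-tert-butyl-2,2'-bipyridine, THF/DMF, room temperature) should then form the same C9–C10 bond selectively, without statistical pairing, and give 7 directly; the ester should tolerate the organozinc.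

Step 1. What may go wrong: over-esterification to the diester, and incomplete separation of the half ester from the large excess of diacid. Fallback, from 2 back to 3: commercial 10-hydroxydecanoic acid (OCCCCCCCCCC(=O)O) would be esterified with an excess of 2 (TsOH cat., toluene, Dean–Stark; any oligoester of the hydroxy acid is transesterified by the excess alcohol) to give 2-phenylethyl 10-hydroxydecanoate F3. Oxidation of its primary alcohol to the acid with catalytic TEMPO and PhI(OAc)2 in MeCN–H2O should give 3 without any statistical desymmetrisation.

Further compounds
F1 | step 2 | 1-(1,3-dioxoisoindolin-2-yl) 10-(2-phenylethyl) decanedioate | O=C(CCCCCCCCC(=O)OCCc1ccccc1)ON1C(=O)c2ccccc2C1=O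
F2 | step 2 | dodecylzinc bromide | CCCCCCCCCCCC[Zn]Br
F3 | step 1 | 2-phenylethyl 10-hydroxydecanoate | OCCCCCCCCCC(=O)OCCc1ccccc1
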